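## The problem

Broussoflavonol C (30) is an achiral flavonol: a phloroglucinol-type ring A is fused to the 3-hydroxy-4-pyranone ring C, and C2 of ring C carries the catechol ring B. With no stereocentre to set, the difficulty lies in the substitution pattern and in the fragility of the substituents. Ring A is fully differentiated: C8 carries a quaternary 1,1-dimethylallyl carbon wedged between O1 and O7, and of the three ring A oxygens exactly one (O1, on C8a) must enter the pyranone ring while O5 and O7 must end up free. Ring B carries two neighbouring prenyl groups at C2' and C3' beside the C4',C5' catechol, so the C2–C1' bond joining rings B and C has a prenyl group as its ortho neighbour. The molecule does not survive rough treatment: a prenyl group ortho to a free phenol closes to a chroman in acid, the 1,1-dimethylallyl group between two phenolic oxygens can cyclise or rearrange through a cation, the catechol and the 3-hydroxy-4-pyranone are oxidised in base under air, and three alkenes rule out hydrogenolysis, strong Lewis acids and electrophilic oxidants. Every protecting group therefore has to leave under mild acid or by chelation to the C4 carbonyl. The feature that opens the way is the alternation around ring A: the oxygen-bearing carbons C5, C7 and C8a alternate with C6–H, C4a and the quaternary-substituted C8. This is the pattern formed when a 3-alkoxy-4-alkylcyclobutenone (supplying C8a, C8, C7 and C6) is united with an alkoxyacetylene (supplying C5 and C4a), and the cyclobutenone carbonyl then emerges as O1–H, the only free hydroxyl, next to C8 and to the still unsubstituted C4a.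

## Retrosynthesis

Deprotection (30 ⇒ 29 ⇒ 28). The last bonds cut are O–C bonds of protecting groups: the O5–ethyl bond of 29, and before it the two acetal C–O bonds on ring B and the O7–tert-butyl bond of 28. The choice follows from the key step, in which O5 and O7 receive whatever alkyl group the two ynol ethers carry. The alkyne that delivers O7 is used below room temperature, so it can be the heat-sensitive tert-butyl ynol ether, and O7 becomes acid-labile like the acetals. The alkyne that delivers O5 must survive heating and is the ethyl compound, but O5 sits peri to the C4 carbonyl, the one place where an alkyl ether can be removed by chelation without a strong Lewis acid. Two ethyl ethers would be shorter to make but would leave an unactivated, hindered O7–ethyl bond with no mild way off. The forward steps must spare a prenyl group ortho to a phenol and the C8 side chain.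

Ring C (28 ⇒ 26 ⇒ 18 + 24). The O1–C2 and C3–O bonds are cut together (oxidative cyclisation of the 2'-hydroxychalcone 26), then the C2–C3 bond (aldol condensation of acetophenone 18 with aldehyde 24). A diketone cyclodehydration would close ring C with less regiochemical doubt but needs acid at a stage carrying four acid-labile groups. The chalcone route stays basic throughout and its oxidant touches only the enone. The cut divides the molecule into two fragments of similar size. It asks that the phenoxide close onto the benzylic carbon (six-membered ring) and not onto the α-carbon (aurone), in spite of the 6'-ethoxy group and the ortho prenyl group.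

C4a–C4 (18 ⇒ 17 ⇒ 16 ⇒ 14). The aryl–carbonyl bond is cut back to phenol 14 through salicylaldehyde 16; the methyl group is one further C–C bond, through carbinol 17. A Friedel–Crafts or Fries acylation would be a single step but needs a Lewis acid that the tert-butyl ether and the C8 side chain do not tolerate, and it would have to choose between C4a and C6. A magnesium-mediated formylation attacks only ortho to the free hydroxyl, and C4a is the only open ortho position. Precursor 14 is a trisubstituted phenol with a single free OH. The forward sequence must avoid acid, since carbinol 17 ionises easily.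

Ring A (14 ⇒ 8 + 9). Three bonds are cut: C8a–C4a and C5–C6 (ketene–alkyne [2+2]) and C8–C8a (six-electron electrocyclisation). This takes phenol 14 back to cyclobutenone 8 and ethoxyacetylene 9. The neighbouring option, an aromatic Claisen rearrangement on a preformed phloroglucinol ring, also gives a 2-(1,1-dimethylallyl)phenol. It starts, however, from a ring whose three oxygens must first be told apart, and it cannot direct the side chain between two chosen oxygens. Here the ring is built together with the side chain and with each oxygen already assigned. The precursors are a four-membered ring and a two-carbon alkyne. The forward step needs the donor-substituted cyclobutenone to open below the temperature at which 9 fragments, and the [2+2] step to follow the polarity of ketene and ynol ether.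

Cyclobutenone (8 ⇒ 6 + 4; 6 ⇒ 5; 4 ⇒ 2 ⇒ 1). The C1–C2 and C3–C4 bonds of 8 are cut by a second ketene–ynol ether [2+2] between ketene 7 (from acid chloride 6, hence from acid 5) and tert-butoxyacetylene 4. The quaternary carbon is bought ready-made in 5, so no bond to a tertiary centre is ever formed on an arene. Alkyne 4 is made, not bought, and goes back through dichlorovinyl ether 2 to trichloroethylene 1. The [2+2] step must run at or below room temperature, where 4 does not yet lose isobutene.

Ring B (24 ⇒ 22 ⇒ 21 ⇒ 20 ⇒ 19). The two aryl–CH2 bonds of 24 are cut to dibromide 22 (twofold Stille prenylation, which tolerates the aldehyde). Dibromide 22 goes back by protection, demethylation and bromination to 5-bromovanillin 19, whose substituents already map onto C1', C3', C4' and C5'. The second bromine enters para to the methoxy group, the more accessible of the two free positions, which is the future C2'. Making the aryl carbon the electrophile keeps the aldehyde unprotected. The price is the linear/branched question of the allyl transfer and the crowding of the second coupling.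

## Roads not taken

Alternative 1: This road spends its key step on ring B and cuts the two ArCH2–CH= bonds of the prenyl groups. 1-Bromo-2,3-bis(bromomethyl)-4,5-bis(methoxymethoxy)benzene A2 would be coupled twice with 2-methylprop-1-enylmagnesium bromide A3 under copper catalysis to give 1-bromo-4,5-bis(methoxymethoxy)-2,3-bis(3-methylbut-2-enyl)benzene A1. Bromine–lithium exchange on A1 and formylation would then lead to aldehyde 24.
- Merit: each prenyl group of A1 is assembled from a benzylic carbon and the vinyl nucleophile A3, so the linear/branched question of an allyl transfer never arises. In this respect it is safer than step 12.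
- Weak points: A2 needs a double benzylic bromination of an electron-rich 3,4-dioxygenated ortho-xylene, where nuclear bromination and attack on acetal C–H bonds compete, so the phenols would have to travel in another form and be re-protected. An ortho-bis(bromomethyl)arene such as A2 is prone to 1,4-reductive elimination to an ortho-quinodimethane when it meets A3 and a copper catalyst. The formyl group has to be added to A1 afterwards. Above all, the road leaves the ring A problem (the C8 quaternary carbon and the choice of O1) to other means.
- Comparison: against the better regiochemical security of the route through A1 the chosen plan sets a four-step passage from 19 to 24 with the aldehyde present from the start, a metathesis fallback that removes the allyl-transfer question, and a key step used where the structure is hardest.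

Alternative 2: Here the O1–C8a bond is cut. A carbonate base in a dipolar aprotic solvent would convert the 2-fluoroaryl 1,3-diketone A5 into its enolate, whose far oxygen would displace fluoride at C8a and close ring C as the fully protected flavonol A4, which carries allyl ethers at O5 and O7 and methoxymethyl ethers at O3, O4' and O5'.
- Merits: ring C is closed by C–O bond formation from a diketone that already carries the C3 oxygen, so no aurone can form. The allyl and methoxymethyl groups of A4 leave under zerovalent palladium and mild acid, which is gentler than the ethyl ether at O5 of the chosen plan.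
- Weak points: C8a of A5 is flanked by the quaternary C8. The alkoxy groups at C5 and C7 push electron density onto C4a, C6 and C8, the positions that must carry the charge of the Meisenheimer intermediate, so a single acyl group has to activate a hindered fluoride. Allyl aryl ethers begin to undergo Claisen rearrangement if the displacement needs strong heating. A5 also presupposes a fluoroarene building block that already holds the 1,1-dimethylallyl group between fluorine and an oxygen, so the hardest bond of ring A is moved into an unsolved precursor.
- Comparison: the chosen plan answers the protecting-group advantage of A4 with a tert-butyl ether at O7 and a chelation-cleavable ethyl ether at O5, and the aurone question with a diketone fallback. In return it makes the C8 attachment and the O1/O5/O7 differentiation in one step.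

Alternative 3: This road cuts the two C–CH3 bonds of the quaternary carbon. 4,6-Bis(methoxymethoxy)benzofuran-2(3H)-one A7 would be deprotonated and methylated twice to 4,6-bis(methoxymethoxy)-3,3-dimethylbenzofuran-2-one A6. Half-reduction of the lactone A6 and methylenation of the lactol would give 3,5-bis(methoxymethoxy)-2-(2-methylbut-3-en-2-yl)phenol A8, the counterpart of 14.
- Merits: every step is textbook enolate or carbonyl chemistry. The lactone oxygen of A6 becomes O1, so the oxygens are differentiated just as in 14. A8 carries two methoxymethyl ethers, so the endgame would need one acid step and no MgI2; on protecting groups this road is better than the chosen one.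
- Weak points: A7 must first be built on phloroglucinol A9 (C-alkylation with a two-carbon acid unit, lactonisation, protection of two of three similar hydroxyls), and A9 offers nothing to tell its hydroxyls apart. The enolate of the aryl-fused lactone A7 is ambident, and the second methylation creates a neopentyl centre beside an ortho substituent. The reduction of A6 has to stop at a lactol whose aldehyde form, next to a quaternary carbon, must then be methylenated. The sequence to A8 is linear and about as long as steps 1–5.
- Comparison: the two roads are close. Against the safer individual steps through A6 the chosen plan sets a convergent assembly of ring A from two small fragments, an oxygen pattern fixed by mechanism and not by selective protection, and formation of the aryl–quaternary bond in the ring-forming step itself. It pays with an untested substitution pattern in step 5 and one extra deprotection.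

Key step: step 5

Remark on the chemistry: the target has no stereocentre; the stereocentres of 8, 11, 13, 17, 25 and 27 are transient and racemic. Alkyne 4 is treated as a reagent to be prepared and used fresh.

Step 1
Reactants: 1 trichloroethylene
Product: 2 tert-butyl (E)-1,2-dichlorovinyl ether
Conditions: KOt-Bu, THF, −50 °C to rt
Reagents that add atoms: potassium tert-butoxide, CC(C)(C)[O-].[K+]
Why: Base-induced dehydrochlorination of 1 to dichloroacetylene and anti addition of tert-butoxide and a proton (addition–elimination route to 1,2-dichlorovinyl ethers) should give 2; the anti addition sets the E geometry.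

Step 2
Reactants: 2 tert-butyl (E)-1,2-dichlorovinyl ether
Product: 4 tert-butoxyacetylene, via lithium tert-butoxyacetylide 3 (not isolated)
Conditions: n-BuLi (2.2 equiv), Et2O, −78 to −40 °C; MeOH, −78 °C; cold aqueous wash, dried ethereal solution used at once
Reagents that add atoms: none
Why: Deprotonation and β-elimination give the chloroalkynyl ether, chlorine–lithium exchange gives acetylide 3, and cold protonation gives 4 (standard dichlorovinyl ether route to ynol ethers); 4 is kept cold because it loses isobutene by a retro-ene reaction on warming.

Step 3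
Reactants: 5 3,3-dimethylpent-4-enoic acid
Product: 6 3,3-dimethylpent-4-enoyl chloride
Conditions: (COCl)2, DMF (cat.), CH2Cl2, 0 °C to rt
Reagents that add atoms: oxalyl chloride, O=C(Cl)C(=O)Cl
Why: Standard acid chloride formation through the Vilsmeier-type chloroiminium species; the isolated terminal alkene is inert.

Step 4
Reactants: 6 3,3-dimethylpent-4-enoyl chloride; 4 tert-butoxyacetylene
Product: 8 3-tert-butoxy-4-(2-methylbut-3-en-2-yl)cyclobut-2-en-1-one (racemic), via ketene 7 (not isolated)
Conditions: Et3N, Et2O, 0 to 20 °C, slow addition of 6
Reagents that add atoms: none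
Why: Dehydrochlorination gives aldoketene 7, which undergoes the known regioselective ketene–ynol ether [2+2] cycloaddition: the nucleophilic CH carbon of 4 bonds to the ketene carbonyl carbon and the oxygen-bearing carbon to the ketene α-carbon, giving the 3-alkoxy-4-alkyl pattern; the new stereocentre is racemic and is erased in step 5, and the low temperature keeps 4 below its fragmentation threshold.

Step 5
Reactants: 8 3-tert-butoxy-4-(2-methylbut-3-en-2-yl)cyclobut-2-en-1-one; 9 ethoxyacetylene
Product: 14 3-tert-butoxy-5-ethoxy-2-(2-methylbut-3-en-2-yl)phenol, via vinylketene 10 (not isolated), via vinylcyclobutenone 11 (not isolated), via dienylketene 12 (not isolated), via cyclohexadienone 13 (not isolated)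
Conditions: 9 (3 equiv), toluene, 85–95 °C, sealed tube; then K2CO3, MeOH, rt
Reagents that add atoms: none
Why: Danheiser benzannulation (thermal cyclobutenone–ynol ether cascade): conrotatory four-electron opening of 8 at the C1–C4 bond, with the tert-alkyl group turning outward, gives vinylketene 10. Its ketene unit adds 9 in a polarity-matched [2+2] cycloaddition, the nucleophilic CH carbon of 9 bonding to the ketene carbonyl carbon (future C8a–C4a) and the ethoxy-bearing carbon to the ketene α-carbon (future C5–C6), which gives 11. Reversible four-electron opening of 11 funnels through dienylketene 12 with the alkenyl group turned inward, and disrotatory six-electron electrocyclisation of 12 forms C8–C8a and closes ring A as dienone 13, which tautomerises to 14. The closest known reactions are benzannulations of alkyl-substituted cyclobutenones with alkoxyacetylenes to give resorcinol monoethers; the donor pattern of 8 is untested for the first opening, but 11, a 3-alkoxy-4-substituted cyclobutenone of the kind every such cascade passes through, opens under the same conditions. Ring A is thus closed by a 6π electrocyclisation, preceded by a transient four-membered ring from the [2+2] step. No stereocentre survives, since those of 8, 11 and 13 are lost on aromatisation. The selectivity needed is regiochemical and is secured by the polarity of the ketene–ynol ether pair, which puts the ethoxy group meta to the new hydroxyl, and by the origin of that hydroxyl in the ketene carbonyl, which makes it the only free OH, ortho to the quaternary carbon and to the open C4a position. The carbonate treatment cleaves any aryl ester formed when 14 captures a ketene.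

Step 6
Reactants: 14 3-tert-butoxy-5-ethoxy-2-(2-methylbut-3-en-2-yl)phenol
Product: 16 4-tert-butoxy-6-ethoxy-2-hydroxy-3-(2-methylbut-3-en-2-yl)benzaldehyde, via salicyl alcohol 15 (not isolated)
Conditions: MgCl2, Et3N, (CH2O)n, MeCN, reflux
Reagents that add atoms: paraformaldehyde (as formaldehyde), C=O
Why: Casnati–Skattebøl ortho-formylation: the magnesium phenoxide delivers formaldehyde only to the ortho carbon (the single open one, future C4a), and the hydroxymethyl intermediate 15 is oxidised by hydride transfer to a second formaldehyde; 2-tert-alkylphenols are standard substrates and the conditions are non-acidic.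

Step 7
Reactants: 16 4-tert-butoxy-6-ethoxy-2-hydroxy-3-(2-methylbut-3-en-2-yl)benzaldehyde
Product: 17 3-tert-butoxy-5-ethoxy-6-(1-hydroxyethyl)-2-(2-methylbut-3-en-2-yl)phenol (racemic)
Conditions: MeMgBr (3 equiv), THF, 0 °C; aq. NH4Cl; crude product used directly
Reagents that add atoms: methylmagnesium bromide, C[Mg]Br
Why: Grignard addition to the aldehyde after deprotonation of the phenol by the first equivalent; the carbinol centre is racemic and disappears in step 8, and the electron-rich ortho-hydroxybenzyl alcohol is not exposed to acid or silica for long.

Step 8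
Reactants: 17 3-tert-butoxy-5-ethoxy-6-(1-hydroxyethyl)-2-(2-methylbut-3-en-2-yl)phenol
Product: 18 1-[4-tert-butoxy-6-ethoxy-2-hydroxy-3-(2-methylbut-3-en-2-yl)phenyl]ethan-1-one
Conditions: MnO2, CH2Cl2, rt
Reagents that add atoms: none
Why: MnO2 oxidation of an activated benzylic alcohol under neutral conditions; the alkene, the tert-butyl ether and the phenol (hydrogen-bonded to the new carbonyl) should be untouched.

Step 9
Reactants: 19 5-bromovanillin
Product: 20 5,6-dibromovanillin (2,3-dibromo-4-hydroxy-5-methoxybenzaldehyde)
Conditions: Br2, NaOAc, Fe powder (cat.), AcOH, rt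
Reagents that add atoms: bromine, BrBr
Why: Electrophilic aromatic bromination; the position para to the methoxy group is activated and more accessible than the carbon between the formyl and methoxy groups, so the second bromine should enter next to the first (future C2').

Step 10
Reactants: 20 5,6-dibromovanillin
Product: 21 2,3-dibromo-4,5-dihydroxybenzaldehyde
Conditions: BBr3, CH2Cl2, −78 °C to rt; H2O
Reagents that add atoms: none
Why: BBr3 cleavage of the aryl methyl ether, carried out before any acid-sensitive group is present; the aldehyde is regenerated on aqueous work-up.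

Step 11
Reactants: 21 2,3-dibromo-4,5-dihydroxybenzaldehyde
Product: 22 2,3-dibromo-4,5-bis(methoxymethoxy)benzaldehyde
Conditions: MOMCl, i-Pr2NEt, CH2Cl2, 0 °C to rt
Reagents that add atoms: chloromethyl methyl ether, COCCl
Why: Standard O-alkylation of both phenols to acetals that survive base, peroxide and palladium and leave in mild acid.

Step 12
Reactants: 22 2,3-dibromo-4,5-bis(methoxymethoxy)benzaldehyde
Product: 24 4,5-bis(methoxymethoxy)-2,3-bis(3-methylbut-2-enyl)benzaldehyde, via monoprenyl bromide 23 (not isolated)
Conditions: tributyl(3-methylbut-2-enyl)stannane (3 equiv), Pd(PPh3)4 (10 mol%), DMF, 100 °C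
Reagents that add atoms: tributyl(3-methylbut-2-en-1-yl)stannane, CCCC[Sn](CCCC)(CCCC)CC=C(C)C
Why: Twofold Stille coupling; oxidative addition should occur first at the bromide ortho to the formyl group, and reductive elimination at the unsubstituted allyl terminus should give the linear prenyl group each time; the allylstannane is not expected to add to the free aldehyde without a Lewis acid.

Step 13
Reactants: 18 1-[4-tert-butoxy-6-ethoxy-2-hydroxy-3-(2-methylbut-3-en-2-yl)phenyl]ethan-1-one; 24 4,5-bis(methoxymethoxy)-2,3-bis(3-methylbut-2-enyl)benzaldehyde
Product: 26 (E)-1-[4-tert-butoxy-6-ethoxy-2-hydroxy-3-(2-methylbut-3-en-2-yl)phenyl]-3-[4,5-bis(methoxymethoxy)-2,3-bis(3-methylbut-2-enyl)phenyl]prop-2-en-1-one, via aldol adduct 25 (not isolated)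
Conditions: KOH, EtOH/THF, rt
Reagents that add atoms: none
Why: Claisen–Schmidt condensation: the enolate of 18 adds to the non-enolisable aldehyde 24 and E1cB dehydration of 25 gives the thermodynamically favoured E-chalcone; the phenoxide form disfavours flavanone closure, and all protecting groups are base-stable.

Step 14
Reactants: 26 the (E)-chalcone of step 13
Product: 28 7-tert-butoxy-5-ethoxy-3-hydroxy-2-[4,5-bis(methoxymethoxy)-2,3-bis(3-methylbut-2-enyl)phenyl]-8-(2-methylbut-3-en-2-yl)chromen-4-one, via dihydroflavonol 27 (not isolated)
Conditions: H2O2 (30% aq.), NaOH, MeOH/THF, 0 °C to rt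
Reagents that add atoms: hydrogen peroxide, OO
Why: Algar–Flynn–Oyamada reaction: the hydroperoxide anion oxidises only the enone, the phenoxide closes onto the benzylic β-carbon to give the trans dihydroflavonol 27, and the alkaline peroxide dehydrogenates it to the flavonol; the two transient stereocentres vanish and the isolated alkenes are inert to a nucleophilic oxidant.

Step 15
Reactants: 28 the protected flavonol of step 14
Product: 29 2-[4,5-dihydroxy-2,3-bis(3-methylbut-2-enyl)phenyl]-5-ethoxy-3,7-dihydroxy-8-(2-methylbut-3-en-2-yl)chromen-4-one
Conditions: HCl (3 M aq.), MeOH/THF, 50 °C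
Reagents that add atoms: none
Why: Acid-catalysed methanolysis of both methoxymethyl acetals and SN1 cleavage of the aryl tert-butyl ether (helped by the leaving phenol para to the carbonyl-bearing carbon and by relief of strain beside the quaternary C8); the ethyl ether is untouched, and the mildness is chosen to avoid chroman formation from the prenyl group ortho to the freed C4' hydroxyl.

Step 16
Reactants: 29 the 5-O-ethyl flavonol of step 15
Product: 30 broussoflavonol C
Conditions: MgI2·OEt2 (excess), THF, 60 °C, argon; aq. Na2S2O3/NH4Cl
Reagents that add atoms: none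
Why: Chelation-assisted dealkylation: magnesium bridges the C4 carbonyl and O5, and iodide removes the ethyl group by SN2; only the ether peri to the carbonyl can react, and the closely related MgI2 dealkylation of 5-alkoxyflavonoids carrying prenyl groups and free phenols is a known reaction type.

Compound list

1 | trichloroethylene | ClC=C(Cl)Cl | starting material
2 | tert-butyl (E)-1,2-dichlorovinyl ether | Cl/C=C(\OC(C)(C)C)Cl | intermediate
3 | lithium tert-butoxyacetylide | [Li]C#COC(C)(C)C | intermediate (not isolated)
4 | tert-butoxyacetylene (2-ethynyloxy-2-methylpropane) | C#COC(C)(C)C | intermediate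
5 | 3,3-dimethylpent-4-enoic acid | C=CC(C)(C)CC(=O)O | starting material
6 | 3,3-dimethylpent-4-enoyl chloride | C=CC(C)(C)CC(=O)Cl | intermediate
7 | (2-methylbut-3-en-2-yl)ketene (3,3-dimethylpenta-1,4-dien-1-one) | C=CC(C)(C)C=C=O | intermediate (not isolated)
8 | 3-tert-butoxy-4-(2-methylbut-3-en-2-yl)cyclobut-2-en-1-one (racemic) | CC(C)(C)OC1=CC(=O)C1C(C)(C)C=C | intermediate
9 | ethoxyacetylene | C#COCC | starting material
10 | (3Z)-3-tert-butoxy-5,5-dimethylhepta-1,3,6-trien-1-one | O=C=C/C(OC(C)(C)C)=C/C(C)(C)C=C | intermediate (not isolated)
11 | 4-[(1Z)-1-tert-butoxy-3,3-dimethylpenta-1,4-dienyl]-3-ethoxycyclobut-2-en-1-one (racemic) | CCOC1=CC(=O)C1/C(OC(C)(C)C)=C/C(C)(C)C=C | intermediate (not isolated)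
12 | (3E,5Z)-5-tert-butoxy-3-ethoxy-7,7-dimethylnona-1,3,5,8-tetraen-1-one | O=C=C/C(OCC)=C\C(OC(C)(C)C)=C\C(C)(C)C=C | intermediate (not isolated)
13 | 5-tert-butoxy-3-ethoxy-6-(2-methylbut-3-en-2-yl)cyclohexa-2,4-dien-1-one (racemic) | CCOC1=CC(=O)C(C(C)(C)C=C)C(OC(C)(C)C)=C1 | intermediate (not isolated)
14 | 3-tert-butoxy-5-ethoxy-2-(2-methylbut-3-en-2-yl)phenol | C=CC(C)(C)c1c(O)cc(OCC)cc1OC(C)(C)C | intermediate
15 | 3-tert-butoxy-5-ethoxy-6-(hydroxymethyl)-2-(2-methylbut-3-en-2-yl)phenol | C=CC(C)(C)c1c(O)c(CO)c(OCC)cc1OC(C)(C)C | intermediate (not isolated)
16 | 4-tert-butoxy-6-ethoxy-2-hydroxy-3-(2-methylbut-3-en-2-yl)benzaldehyde | C=CC(C)(C)c1c(O)c(C=O)c(OCC)cc1OC(C)(C)C | intermediate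
17 | 3-tert-butoxy-5-ethoxy-6-(1-hydroxyethyl)-2-(2-methylbut-3-en-2-yl)phenol (racemic) | C=CC(C)(C)c1c(O)c(C(C)O)c(OCC)cc1OC(C)(C)C | intermediate
18 | 1-[4-tert-butoxy-6-ethoxy-2-hydroxy-3-(2-methylbut-3-en-2-yl)phenyl]ethan-1-one | CC(=O)c1c(O)c(C(C)(C)C=C)c(OC(C)(C)C)cc1OCC | intermediate
19 | 5-bromovanillin (3-bromo-4-hydroxy-5-methoxybenzaldehyde) | COc1cc(C=O)cc(Br)c1O | starting material
20 | 5,6-dibromovanillin (2,3-dibromo-4-hydroxy-5-methoxybenzaldehyde) | COc1cc(C=O)c(Br)c(Br)c1O | intermediate
21 | 2,3-dibromo-4,5-dihydroxybenzaldehyde | O=Cc1cc(O)c(O)c(Br)c1Br | intermediate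
22 | 2,3-dibromo-4,5-bis(methoxymethoxy)benzaldehyde | O=Cc1cc(OCOC)c(OCOC)c(Br)c1Br | intermediate
23 | 3-bromo-4,5-bis(methoxymethoxy)-2-(3-methylbut-2-enyl)benzaldehyde | O=Cc1cc(OCOC)c(OCOC)c(Br)c1CC=C(C)C | intermediate (not isolated)
24 | 4,5-bis(methoxymethoxy)-2,3-bis(3-methylbut-2-enyl)benzaldehyde | O=Cc1cc(OCOC)c(OCOC)c(CC=C(C)C)c1CC=C(C)C | intermediate
25 | 1-[4-tert-butoxy-6-ethoxy-2-hydroxy-3-(2-methylbut-3-en-2-yl)phenyl]-3-hydroxy-3-[4,5-bis(methoxymethoxy)-2,3-bis(3-methylbut-2-enyl)phenyl]propan-1-one (racemic) | CCOc1cc(OC(C)(C)C)c(C(C)(C)C=C)c(O)c1C(=O)CC(O)c1cc(OCOC)c(OCOC)c(CC=C(C)C)c1CC=C(C)C | intermediate (not isolated)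
26 | (E)-1-[4-tert-butoxy-6-ethoxy-2-hydroxy-3-(2-methylbut-3-en-2-yl)phenyl]-3-[4,5-bis(methoxymethoxy)-2,3-bis(3-methylbut-2-enyl)phenyl]prop-2-en-1-one | CCOc1cc(OC(C)(C)C)c(C(C)(C)C=C)c(O)c1C(=O)/C=C/c1cc(OCOC)c(OCOC)c(CC=C(C)C)c1CC=C(C)C | intermediate
27 | (2R*,3R*)-7-tert-butoxy-5-ethoxy-3-hydroxy-2-[4,5-bis(methoxymethoxy)-2,3-bis(3-methylbut-2-enyl)phenyl]-8-(2-methylbut-3-en-2-yl)-2,3-dihydrochromen-4-one (trans, racemic, one enantiomer drawn) | O=C1c2c(OCC)cc(OC(C)(C)C)c(C(C)(C)C=C)c2O[C@H](c2cc(OCOC)c(OCOC)c(CC=C(C)C)c2CC=C(C)C)[C@H]1O | intermediate (not isolated)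
28 | 7-tert-butoxy-5-ethoxy-3-hydroxy-2-[4,5-bis(methoxymethoxy)-2,3-bis(3-methylbut-2-enyl)phenyl]-8-(2-methylbut-3-en-2-yl)chromen-4-one | CCOc1cc(OC(C)(C)C)c(C(C)(C)C=C)c2oc(-c3cc(OCOC)c(OCOC)c(CC=C(C)C)c3CC=C(C)C)c(O)c(=O)c12 | intermediate
29 | 2-[4,5-dihydroxy-2,3-bis(3-methylbut-2-enyl)phenyl]-5-ethoxy-3,7-dihydroxy-8-(2-methylbut-3-en-2-yl)chromen-4-one | CCOc1cc(O)c(C(C)(C)C=C)c2oc(-c3cc(O)c(O)c(CC=C(C)C)c3CC=C(C)C)c(O)c(=O)c12 | intermediate
30 | broussoflavonol C, 2-[4,5-dihydroxy-2,3-bis(3-methylbut-2-enyl)phenyl]-3,5,7-trihydroxy-8-(2-methylbut-3-en-2-yl)chromen-4-one | C=CC(C)(C)c1c(O)cc(O)c2c(=O)c(O)c(-c3cc(O)c(O)c(CC=C(C)C)c3CC=C(C)C)oc12 | target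

Total step count: 16. Longest linear sequence: 11 steps (steps 1, 2, 4, 5, 6, 7, 8, 13, 14, 15, 16, from 1 to 30).

Steps least certain to work

Step 5 (key step). The first ring opening may be slow, because the 3-alkoxy group stabilises 8 as a vinylogous ester and the 4-substituent is a bulky alkyl group, not an accelerating alkenyl or aryl group. At the temperatures then needed, 9 fragments by a retro-ene reaction to ethylene and ketene, which starves the cascade and acylates the product; traces of acid could also strip isobutene from the enol ether of 8. The fallback sets out from 8 and 9 and comes back at 14. It drives the first pericyclic event with light instead of heat: irradiation at about 300 nm of 8 with excess 9 at room temperature should open the enone chromophore to 10 (a known photochemical mode of cyclobutenones), adduct 11 should accumulate, and brief warming to 70–80 °C, where 11 opens readily and 9 is still intact, should complete the sequence. It makes no compound beyond those already listed, which the entry F0 records.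

Step 14. Closure of the phenoxide at the α-carbon (five-membered ring, leading to an aurone) may compete with closure at the β-carbon, since the 6'-ethoxy group twists the carbonyl out of plane and the ortho prenyl group shields the β-carbon. The fallback sets out from 16 and 24 and comes back at 29; it installs the C3 oxygen before ring closure, so that only the six-membered ring can form. Addition of (methoxymethoxy)methyllithium (from tributyl[(methoxymethoxy)methyl]stannane and n-BuLi, THF, −78 °C, in excess to allow for the phenol) to 16 would give 3-tert-butoxy-5-ethoxy-6-[1-hydroxy-2-(methoxymethoxy)ethyl]-2-(2-methylbut-3-en-2-yl)phenol F1. MnO2 oxidation would give 1-[4-tert-butoxy-6-ethoxy-2-hydroxy-3-(2-methylbut-3-en-2-yl)phenyl]-2-(methoxymethoxy)ethan-1-one F2. Aldol addition of the dianion of F2 (LiN(SiMe3)2, THF, −78 °C) to 24 would give 1-[4-tert-butoxy-6-ethoxy-2-hydroxy-3-(2-methylbut-3-en-2-yl)phenyl]-3-hydroxy-2-(methoxymethoxy)-3-[4,5-bis(methoxymethoxy)-2,3-bis(3-methylbut-2-enyl)phenyl]propan-1-one F3. Dess–Martin oxidation would give 1-[4-tert-butoxy-6-ethoxy-2-hydroxy-3-(2-methylbut-3-en-2-yl)phenyl]-2-(methoxymethoxy)-3-[4,5-bis(methoxymethoxy)-2,3-bis(3-methylbut-2-enyl)phenyl]propane-1,3-dione F4. Methanolic HCl at 50 °C would then close ring C by acid-catalysed cyclodehydration of F4 through the phenolic oxygen (the ring-closing stage of a Baker–Venkataraman flavone synthesis) and remove the three acetals and the tert-butyl ether, giving 29.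

Step 12. The second oxidative addition, at a bromide flanked by a prenyl group and an acetal oxygen, may stall at 23; allyl transposition may deliver some 1,1-dimethylallyl isomer; protodebromination may compete. The fallback sets out from 22 and comes back at 24, and removes the regiochemical question. Twofold Stille coupling with allyltributylstannane (Pd(PPh3)4, toluene, 100 °C) would give 4,5-bis(methoxymethoxy)-2,3-di(prop-2-enyl)benzaldehyde F5. Cross-metathesis of both allyl groups of F5 with 2-methylbut-2-ene (second-generation Grubbs catalyst, CH2Cl2, 40 °C) would then give 24.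

Step 16. Iodide attack on ethyl is slower than on methyl, magnesium is shared among the catechol, the 3-hydroxy-4-keto site and the O5/C4 site, and prolonged heating risks acid-promoted cyclisation of the prenyl group onto the C4' hydroxyl. The fallback sets out from 28 and comes back at 30; it removes the ethyl group by nucleophilic attack on a fully protected substrate, before any phenol is free. MOMCl/i-Pr2NEt would convert 28 into 7-tert-butoxy-5-ethoxy-3-(methoxymethoxy)-2-[4,5-bis(methoxymethoxy)-2,3-bis(3-methylbut-2-enyl)phenyl]-8-(2-methylbut-3-en-2-yl)chromen-4-one F6. NaSEt in DMF at 100 °C would cleave the one ether activated by the ortho carbonyl and give 7-tert-butoxy-5-hydroxy-3-(methoxymethoxy)-2-[4,5-bis(methoxymethoxy)-2,3-bis(3-methylbut-2-enyl)phenyl]-8-(2-methylbut-3-en-2-yl)chromen-4-one F7. Methanolic HCl at 50 °C would then remove the three acetals and the tert-butyl ether of F7 to give 30.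

Further compounds

F0 | step 5 | none | none
F1 | step 14 | 3-tert-butoxy-5-ethoxy-6-[1-hydroxy-2-(methoxymethoxy)ethyl]-2-(2-methylbut-3-en-2-yl)phenol (racemic) | C=CC(C)(C)c1c(O)c(C(O)COCOC)c(OCC)cc1OC(C)(C)C
F2 | step 14 | 1-[4-tert-butoxy-6-ethoxy-2-hydroxy-3-(2-methylbut-3-en-2-yl)phenyl]-2-(methoxymethoxy)ethan-1-one | C=CC(C)(C)c1c(O)c(C(=O)COCOC)c(OCC)cc1OC(C)(C)C
F3 | step 14 | 1-[4-tert-butoxy-6-ethoxy-2-hydroxy-3-(2-methylbut-3-en-2-yl)phenyl]-3-hydroxy-2-(methoxymethoxy)-3-[4,5-bis(methoxymethoxy)-2,3-bis(3-methylbut-2-enyl)phenyl]propan-1-one (mixture of diastereomers) | C=CC(C)(C)c1c(O)c(C(=O)C(OCOC)C(O)c2cc(OCOC)c(OCOC)c(CC=C(C)C)c2CC=C(C)C)c(OCC)cc1OC(C)(C)C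
F4 | step 14 | 1-[4-tert-butoxy-6-ethoxy-2-hydroxy-3-(2-methylbut-3-en-2-yl)phenyl]-2-(methoxymethoxy)-3-[4,5-bis(methoxymethoxy)-2,3-bis(3-methylbut-2-enyl)phenyl]propane-1,3-dione (racemic) | C=CC(C)(C)c1c(O)c(C(=O)C(OCOC)C(=O)c2cc(OCOC)c(OCOC)c(CC=C(C)C)c2CC=C(C)C)c(OCC)cc1OC(C)(C)C
F5 | step 12 | 4,5-bis(methoxymethoxy)-2,3-di(prop-2-enyl)benzaldehyde | O=Cc1cc(OCOC)c(OCOC)c(CC=C)c1CC=C
F6 | step 16 | 7-tert-butoxy-5-ethoxy-3-(methoxymethoxy)-2-[4,5-bis(methoxymethoxy)-2,3-bis(3-methylbut-2-enyl)phenyl]-8-(2-methylbut-3-en-2-yl)chromen-4-one | CCOc1cc(OC(C)(C)C)c(C(C)(C)C=C)c2oc(-c3cc(OCOC)c(OCOC)c(CC=C(C)C)c3CC=C(C)C)c(OCOC)c(=O)c12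
F7 | step 16 | 7-tert-butoxy-5-hydroxy-3-(methoxymethoxy)-2-[4,5-bis(methoxymethoxy)-2,3-bis(3-methylbut-2-enyl)phenyl]-8-(2-methylbut-3-en-2-yl)chromen-4-one | Oc1cc(OC(C)(C)C)c(C(C)(C)C=C)c2oc(-c3cc(OCOC)c(OCOC)c(CC=C(C)C)c3CC=C(C)C)c(OCOC)c(=O)c12
A1 | alternative 1 | 1-bromo-4,5-bis(methoxymethoxy)-2,3-bis(3-methylbut-2-enyl)benzene | Brc1cc(OCOC)c(OCOC)c(CC=C(C)C)c1CC=C(C)C
A2 | alternative 1 | 1-bromo-2,3-bis(bromomethyl)-4,5-bis(methoxymethoxy)benzene | Brc1cc(OCOC)c(OCOC)c(CBr)c1CBr
A3 | alternative 1 | 2-methylprop-1-enylmagnesium bromide | CC(C)=C[Mg]Br
A4 | alternative 2 | 5,7-bis(allyloxy)-3-(methoxymethoxy)-8-(2-methylbut-3-en-2-yl)-2-[4,5-bis(methoxymethoxy)-2,3-bis(3-methylbut-2-enyl)phenyl]chromen-4-one | C=CC(C)(C)c1c(OCC=C)cc(OCC=C)c2c(=O)c(OCOC)c(-c3cc(OCOC)c(OCOC)c(CC=C(C)C)c3CC=C(C)C)oc12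
A5 | alternative 2 | 1-[4,6-bis(allyloxy)-2-fluoro-3-(2-methylbut-3-en-2-yl)phenyl]-2-(methoxymethoxy)-3-[4,5-bis(methoxymethoxy)-2,3-bis(3-methylbut-2-enyl)phenyl]propane-1,3-dione (racemic) | C=CC(C)(C)c1c(F)c(C(=O)C(OCOC)C(=O)c2cc(OCOC)c(OCOC)c(CC=C(C)C)c2CC=C(C)C)c(OCC=C)cc1OCC=C
A6 | alternative 3 | 4,6-bis(methoxymethoxy)-3,3-dimethylbenzofuran-2-one | O=C1Oc2cc(OCOC)cc(OCOC)c2C1(C)C
A7 | alternative 3 | 4,6-bis(methoxymethoxy)benzofuran-2(3H)-one | O=C1Cc2c(OCOC)cc(OCOC)cc2O1
A8 | alternative 3 | 3,5-bis(methoxymethoxy)-2-(2-methylbut-3-en-2-yl)phenol | C=CC(C)(C)c1c(O)cc(OCOC)cc1OCOC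
A9 | alternative 3 | phloroglucinol (benzene-1,3,5-triol) | Oc1cc(O)cc(O)c1
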